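**Plan**

- Retrosynthesis: the 4'- and 5'-hydroxyls are traced back, through a ring-B quinone, to an ethyl and a methyl ether. Ring B is then cut at C1'–C2', C2'–C3' and C5'–C6' into a 2-ethynylchromone, one CO ligand and a methoxy(1-ethoxyvinyl)carbene complex of chromium. The alkyne goes back to a chromone-2-carboxylate, cut at O1–C2 and C2–C3 (oxalate) and at the three C-prenyl bonds.
- Enabling feature: ring B carries oxygen on C2' and C5' (para to each other), a third oxygen on C4' and hydrogen on C3' and C6'. This is the pattern that an alkoxy(α-alkoxyalkenyl)carbene, CO and a terminal alkyne assemble.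
- Forward order: ring A is bought (phloroacetophenone) and prenylated, the pyranone ring is closed second by oxalate Claisen condensation and cyclodehydration, and ring B is built last on the finished triprenylchromone.
- Stereochemistry: the target has no stereocentre and no configured double bond, so nothing has to be controlled.

Key step: step 10

Remark: prenyl stands for 3-methylbut-2-en-1-yl and MOM for methoxymethyl. The keto ester intermediates of the pyranone closure are racemic, partly enolised species whose stereocentres vanish when that ring aromatises.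

**Route**

Step 1
Reactants: 1 2,4,6-trihydroxyacetophenone; 2 prenyl bromide (1-bromo-3-methylbut-2-ene)
Product: 3 2,4,6-trihydroxy-3,5-diprenylacetophenone
Conditions: 2 (2.2 equiv), 10% aq. KOH, 0 °C to rt
Reagents that add atoms: none
Why: C-alkylation of the ambident acylphloroglucinol phenolate in water (C-prenylation), where hydrogen bonding shields the oxygens so that the allylic bromide is taken up by the two free ring carbons C3 and C5.

Step 2
Reactants: 3 2,4,6-trihydroxy-3,5-diprenylacetophenone
Product: 4 2,6-dihydroxy-4-methoxy-3,5-diprenylacetophenone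
Conditions: MeI (1.05 equiv), K2CO3 (1.0 equiv), acetone, rt
Reagents that add atoms: iodomethane (MeI), SMILES CI
Why: Williamson ether synthesis with one equivalent of weak base, which should select the most acidic 4-OH (para to the acetyl group and not chelated to it) while the two carbonyl-bonded ortho hydroxyls stay protonated.

Step 3
Reactants: 4 2,6-dihydroxy-4-methoxy-3,5-diprenylacetophenone
Product: 5 4-methoxy-2,6-bis(methoxymethoxy)-3,5-diprenylacetophenone
Conditions: NaH (2.2 equiv), MOMCl (2.5 equiv), DMF, 0 °C to rt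
Reagents that add atoms: chloromethyl methyl ether (MOMCl), SMILES COCCl
Why: MOM protection of both sodium phenolates by SN2 alkylation with the α-chloro ether, needed so that the enolate chemistry that follows meets no acidic OH.

Step 4
Reactants: 5 4-methoxy-2,6-bis(methoxymethoxy)-3,5-diprenylacetophenone; 2 prenyl bromide
Product: 6 1-[4-methoxy-2,6-bis(methoxymethoxy)-3,5-diprenylphenyl]-5-methylhex-4-en-1-one
Conditions: LiN(i-Pr)2 (1.1 equiv), THF, −78 °C; then 2 (1.2 equiv), −78 to 0 °C
Reagents that add atoms: none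
Why: Alkylation of the kinetic lithium enolate of the aryl methyl ketone by the allylic bromide (SN2), the acetyl methyl group being the only enolisable position.

Step 5
Reactants: 6 1-[4-methoxy-2,6-bis(methoxymethoxy)-3,5-diprenylphenyl]-5-methylhex-4-en-1-one; 7 diethyl oxalate
Product: 11 ethyl 5-hydroxy-7-methoxy-4-oxo-3,6,8-triprenyl-4H-chromene-2-carboxylate, via bis-MOM diketo ester 8 (not isolated), via free bis-phenol diketo ester 9 (not isolated), via 2-hydroxychromanone hemiketal 10 (not isolated)
Conditions: LiN(SiMe3)2 (2.2 equiv), THF, −78 °C; 7 (1.5 equiv), −78 to 0 °C; then aq. HCl (3 mol/L), EtOH, 50 °C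
Reagents that add atoms: none
Why: Crossed Claisen condensation of the ketone enolate with non-enolisable diethyl oxalate (driven by deprotonation of the tricarbonyl product), then acid hydrolysis of the two MOM acetals, 6-exo-trig addition of a phenol to the α-keto ester carbonyl and dehydration of the hemiketal to the aromatic pyranone, which is the classical chromone-2-carboxylate synthesis.

Step 6
Reactants: 11 ethyl 5-hydroxy-7-methoxy-4-oxo-3,6,8-triprenyl-4H-chromene-2-carboxylate
Product: 12 5-hydroxy-2-(hydroxymethyl)-7-methoxy-3,6,8-triprenyl-4H-chromen-4-one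
Conditions: NaBH4 (3 equiv), EtOH/THF, 0 °C to rt
Reagents that add atoms: none
Why: Chemoselective borohydride reduction of the ester, which is activated by the electron-poor pyranone C2, while the vinylogous-ester C4 carbonyl, further deactivated as the chelated 5-phenoxide, should stay intact.

Step 7
Reactants: 12 5-hydroxy-2-(hydroxymethyl)-7-methoxy-3,6,8-triprenyl-4H-chromen-4-one
Product: 13 5-hydroxy-7-methoxy-4-oxo-3,6,8-triprenyl-4H-chromene-2-carbaldehyde
Conditions: activated MnO2 (15 equiv), CH2Cl2, rt
Reagents that add atoms: none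
Why: Heterogeneous MnO2 oxidation of an allylic-type primary alcohol (the CH2OH sits on the C2=C3 double bond) stops at the aldehyde and does not touch the prenyl alkenes or the chelated phenol.

Step 8
Reactants: 13 5-hydroxy-7-methoxy-4-oxo-3,6,8-triprenyl-4H-chromene-2-carbaldehyde
Product: 14 2-ethynyl-5-hydroxy-7-methoxy-3,6,8-triprenyl-4H-chromen-4-one
Conditions: dimethyl (1-diazo-2-oxopropyl)phosphonate (1.5 equiv), K2CO3 (2.5 equiv), MeOH/THF, 0 °C to rt
Reagents that add atoms: dimethyl (1-diazo-2-oxopropyl)phosphonate, SMILES CC(=O)C(=[N+]=[N-])P(=O)(OC)OC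
Why: Ohira–Bestmann variant of the Seyferth–Gilbert homologation, in which methanolysis of the reagent gives the diazomethylphosphonate anion, this adds to the non-enolisable aldehyde, and loss of dimethyl phosphate and N2 leaves an alkylidene carbene that rearranges by 1,2-hydrogen shift to the terminal alkyne.

Step 9
Reactants: 15 ethyl vinyl ether; 16 Cr(CO)6 (hexacarbonylchromium)
Product: 19 pentacarbonyl[(1-ethoxyvinyl)(methoxy)carbene]chromium, via 1-ethoxyvinyllithium 17 (not isolated), via lithium acylchromate 18 (not isolated)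
Conditions: t-BuLi, THF, −78 to 0 °C; 16, THF/Et2O, 0 °C to rt; then Me3OBF4, CH2Cl2/H2O, 0 °C
Reagents that add atoms: trimethyloxonium tetrafluoroborate (Me3OBF4), SMILES C[O+](C)C.F[B-](F)(F)F
Why: Fischer carbene synthesis, namely α-lithiation of the enol ether, addition of the vinyllithium to a CO ligand of Cr(CO)6 and O-methylation of the acylchromate by the hard oxonium salt, a sequence established for other α-alkoxyalkenyllithiums such as lithiated dihydropyran.

Step 10
Reactants: 14 2-ethynyl-5-hydroxy-7-methoxy-3,6,8-triprenyl-4H-chromen-4-one; 19 pentacarbonyl[(1-ethoxyvinyl)(methoxy)carbene]chromium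
Product: 21 2-(4-ethoxy-2-hydroxy-5-methoxyphenyl)-5-hydroxy-7-methoxy-3,6,8-triprenyl-4H-chromen-4-one, via its tricarbonylchromium complex 20 (not isolated)
Conditions: 19 (1.5 equiv), THF (0.1 mol/L), 50 °C, Ar, 16 h; then air, Et2O, rt
Reagents that add atoms: none
Why: Thermal loss of one CO from 19 opens a site for alkyne 14, which inserts into the Cr=C bond to give a vinylcarbene with the chromonyl-bearing carbon on chromium; CO insertion then gives a chromium-bound dienylketene that cyclises and tautomerises to the phenol, first obtained as its Cr(CO)3 complex 20 and freed by air. This is the Dötz benzannulation of an alkoxy(alkenyl)carbene complex of zerovalent chromium with a terminal alkyne, a reaction class that already covers α-alkoxyalkenyl carbenes and conjugated, electron-poor alkynes. Ring B closes by a thermal 6π-electrocyclisation that joins the ketene carbon (C2') to the ethoxyvinyl CH2 (C3') after the two insertions have made C5'–C6' and C1'–C2', so the carbene carbon becomes C5', the inserted CO becomes C2' and the vinyl carbons become C4' and C3'. No stereocentre is formed. The step needs regioselective alkyne insertion, secured by the terminal alkyne, whose only substituent (the chromone) is placed next to the CO-derived carbon; it also needs carbonylation of the vinylcarbene to outrun attack on the C3 prenyl alkene, which the alkenyl carbene and the coordinating solvent THF should favour.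

Step 11
Reactants: 21 2-(4-ethoxy-2-hydroxy-5-methoxyphenyl)-5-hydroxy-7-methoxy-3,6,8-triprenyl-4H-chromen-4-one
Product: 22 2-ethoxy-5-(5-hydroxy-7-methoxy-4-oxo-3,6,8-triprenyl-4H-chromen-2-yl)-1,4-benzoquinone
Conditions: (NH4)2Ce(NO3)6 (2.2 equiv), MeCN/H2O (4:1), 0 °C, 10 min
Reagents that add atoms: water, SMILES O
Why: Oxidative demethylation of a para-methoxyphenol by two equivalents of the one-electron oxidant, with water adding at C5' and methanol leaving, which should be far faster at 0 °C than oxidation of the chelated, carbonyl-deactivated ring A phenol or of the trisubstituted alkenes.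

Step 12
Reactants: 22 2-ethoxy-5-(5-hydroxy-7-methoxy-4-oxo-3,6,8-triprenyl-4H-chromen-2-yl)-1,4-benzoquinone
Product: 24 5-hydroxy-7-methoxy-3,6,8-triprenyl-2-(2,4,5-trihydroxyphenyl)-4H-chromen-4-one (CNP0330304.0), via hydroxyquinone 23 (not isolated)
Conditions: aq. NaOH (0.5 mol/L), THF, 0 °C, Ar; then AcOH to pH 6, Na2S2O4 (excess), H2O/EtOAc, rt, Ar
Reagents that add atoms: water, SMILES O
Why: Addition–elimination of hydroxide at C4' of the vinylogous ester (alkoxyquinone hydrolysis), the more electrophilic C1' being blocked by the chromone, followed by two-electron dithionite reduction of the hydroxyquinone to the 1,2,4-triol under air-free, weakly acidic conditions that leave the 7-methyl ether and the prenyl groups alone.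

**Compound list**

1 | 2,4,6-trihydroxyacetophenone | CC(=O)c1c(O)cc(O)cc1O | starting material
2 | prenyl bromide (1-bromo-3-methylbut-2-ene) | CC(C)=CCBr | starting material
3 | 1-[2,4,6-trihydroxy-3,5-bis(3-methylbut-2-en-1-yl)phenyl]ethan-1-one | CC(=O)c1c(O)c(CC=C(C)C)c(O)c(CC=C(C)C)c1O | intermediate
4 | 1-[2,6-dihydroxy-4-methoxy-3,5-bis(3-methylbut-2-en-1-yl)phenyl]ethan-1-one | CC(=O)c1c(O)c(CC=C(C)C)c(OC)c(CC=C(C)C)c1O | intermediate
5 | 1-[4-methoxy-2,6-bis(methoxymethoxy)-3,5-bis(3-methylbut-2-en-1-yl)phenyl]ethan-1-one | CC(=O)c1c(OCOC)c(CC=C(C)C)c(OC)c(CC=C(C)C)c1OCOC | intermediate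
6 | 1-[4-methoxy-2,6-bis(methoxymethoxy)-3,5-bis(3-methylbut-2-en-1-yl)phenyl]-5-methylhex-4-en-1-one | CC(C)=CCCC(=O)c1c(OCOC)c(CC=C(C)C)c(OC)c(CC=C(C)C)c1OCOC | intermediate
7 | diethyl oxalate | CCOC(=O)C(=O)OCC | starting material
8 | ethyl 3-[4-methoxy-2,6-bis(methoxymethoxy)-3,5-diprenylbenzoyl]-6-methyl-2-oxohept-5-enoate (racemic, partly enolised, not isolated) | CCOC(=O)C(=O)C(CC=C(C)C)C(=O)c1c(OCOC)c(CC=C(C)C)c(OC)c(CC=C(C)C)c1OCOC | intermediate
9 | ethyl 3-(2,6-dihydroxy-4-methoxy-3,5-diprenylbenzoyl)-6-methyl-2-oxohept-5-enoate (racemic, not isolated) | CCOC(=O)C(=O)C(CC=C(C)C)C(=O)c1c(O)c(CC=C(C)C)c(OC)c(CC=C(C)C)c1O | intermediate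
10 | ethyl 2,5-dihydroxy-7-methoxy-4-oxo-3,6,8-triprenylchromane-2-carboxylate (mixture of stereoisomers, not isolated) | CCOC(=O)C1(O)Oc2c(CC=C(C)C)c(OC)c(CC=C(C)C)c(O)c2C(=O)C1CC=C(C)C | intermediate
11 | ethyl 5-hydroxy-7-methoxy-4-oxo-3,6,8-triprenyl-4H-chromene-2-carboxylate | CCOC(=O)c1oc2c(CC=C(C)C)c(OC)c(CC=C(C)C)c(O)c2c(=O)c1CC=C(C)C | intermediate
12 | 5-hydroxy-2-(hydroxymethyl)-7-methoxy-3,6,8-triprenyl-4H-chromen-4-one | OCc1oc2c(CC=C(C)C)c(OC)c(CC=C(C)C)c(O)c2c(=O)c1CC=C(C)C | intermediate
13 | 5-hydroxy-7-methoxy-4-oxo-3,6,8-triprenyl-4H-chromene-2-carbaldehyde | O=Cc1oc2c(CC=C(C)C)c(OC)c(CC=C(C)C)c(O)c2c(=O)c1CC=C(C)C | intermediate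
14 | 2-ethynyl-5-hydroxy-7-methoxy-3,6,8-triprenyl-4H-chromen-4-one | C#Cc1oc2c(CC=C(C)C)c(OC)c(CC=C(C)C)c(O)c2c(=O)c1CC=C(C)C | intermediate
15 | ethyl vinyl ether | C=COCC | starting material
16 | Cr(CO)6 (hexacarbonylchromium) | O=C=[Cr](=C=O)(=C=O)(=C=O)(=C=O)=C=O | starting material
17 | 1-ethoxyvinyllithium (not isolated) | [Li]C(=C)OCC | intermediate
18 | lithium pentacarbonyl(2-ethoxyacryloyl)chromate, Li[(CO)5CrC(O)C(OEt)=CH2] (not isolated) | [Li+].[O-]C(C(=C)OCC)=[Cr](=C=O)(=C=O)(=C=O)(=C=O)=C=O | intermediate
19 | pentacarbonyl[(1-ethoxyvinyl)(methoxy)carbene]chromium, (CO)5Cr=C(OMe)C(OEt)=CH2 | COC(C(=C)OCC)=[Cr](=C=O)(=C=O)(=C=O)(=C=O)=C=O | intermediate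
20 | tricarbonylchromium complex of 21 (Cr(CO)3 η6-bound to ring B, written as a separate fragment; not isolated) | COc1c(CC=C(C)C)c(O)c2c(=O)c(CC=C(C)C)c(-c3cc(OC)c(OCC)cc3O)oc2c1CC=C(C)C.O=C=[Cr](=C=O)=C=O | intermediate
21 | 2-(4-ethoxy-2-hydroxy-5-methoxyphenyl)-5-hydroxy-7-methoxy-3,6,8-triprenyl-4H-chromen-4-one | COc1c(CC=C(C)C)c(O)c2c(=O)c(CC=C(C)C)c(-c3cc(OC)c(OCC)cc3O)oc2c1CC=C(C)C | intermediate
22 | 2-ethoxy-5-(5-hydroxy-7-methoxy-4-oxo-3,6,8-triprenyl-4H-chromen-2-yl)cyclohexa-2,5-diene-1,4-dione | COc1c(CC=C(C)C)c(O)c2c(=O)c(CC=C(C)C)c(C3=CC(=O)C(OCC)=CC3=O)oc2c1CC=C(C)C | intermediate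
23 | 2-hydroxy-5-(5-hydroxy-7-methoxy-4-oxo-3,6,8-triprenyl-4H-chromen-2-yl)cyclohexa-2,5-diene-1,4-dione (not isolated) | COc1c(CC=C(C)C)c(O)c2c(=O)c(CC=C(C)C)c(C3=CC(=O)C(O)=CC3=O)oc2c1CC=C(C)C | intermediate
24 | 5-hydroxy-7-methoxy-3,6,8-tris(3-methylbut-2-en-1-yl)-2-(2,4,5-trihydroxyphenyl)-4H-chromen-4-one (CNP0330304.0) | COc1c(CC=C(C)C)c(O)c2c(=O)c(CC=C(C)C)c(-c3cc(O)c(O)cc3O)oc2c1CC=C(C)C | target

**Count**

Total steps: 12. Longest linear sequence: 11 (steps 1 to 8, then 10 to 12); step 9 is a one-step side branch.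

**Steps most likely to fail**

Step 10. The conjugated, electron-poor alkyne may insert slowly, so that thermal decay of the carbene competes. The vinylcarbene may also be intercepted by the neighbouring C3 prenyl alkene, or cyclise without CO uptake, instead of carbonylating. The fallback abandons the benzannulation for a classical diketone closure of the pyranone ring with ring B already in place. It sets out from 6, whose lithium enolate (LiN(i-Pr)2, THF, −78 °C) should add to 2,4,5-tris(allyloxy)benzaldehyde F1 (from commercial 2,4,5-trihydroxybenzaldehyde, allyl bromide and K2CO3) to give the aldol adduct F2. Dess–Martin periodinane should oxidise this to the 1,3-diketone F3. Aqueous HCl in EtOH should then remove both MOM groups and cyclodehydrate to the tri-O-allyl flavone F4; closure is unambiguous because ring B carries no free hydroxyl. Pd(PPh3)4 with morpholine should cleave the three allyl ethers without touching the C-prenyl groups, and the route is rejoined at 24.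

Step 8. Methoxide generated from K2CO3 in MeOH may add to C2 of the pyranone or to the newly formed, chromone-activated alkyne, with ring opening or enol ether formation instead of clean homologation. The fallback replaces the diazo homologation by olefination and elimination under aprotic conditions. It sets out from 13, which with the ylide from (bromomethyl)triphenylphosphonium bromide and KOt-Bu (THF, −78 °C, one extra equivalent of base for the phenol) should give 2-[(Z)-2-bromovinyl]-5-hydroxy-7-methoxy-3,6,8-triprenyl-4H-chromen-4-one F5. Anti elimination of HBr with further KOt-Bu should deliver the alkyne, rejoining the route at 14.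

Step 5. During MOM cleavage and dehydration in warm mineral acid, a phenol may add to an adjacent prenyl double bond (chroman formation) or a prenyl group may be hydrated; the hindered enolate may also condense incompletely with the oxalate. The fallback separates deprotection from ring closure and uses only weak acid for the latter. It sets out from 6, whose MOM groups should be removed by ZnBr2 and n-PrSH in CH2Cl2 at 0 °C to give 1-(2,6-dihydroxy-4-methoxy-3,5-diprenylphenyl)-5-methylhex-4-en-1-one F6. Classical condensation of F6 with 7 and NaOEt in EtOH should give 9 as its sodium salt, where the route is rejoined; AcOH at 60 °C should then close it through 10 to 11.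

**Further compounds**

F1 | step 10 | 2,4,5-tris(allyloxy)benzaldehyde | C=CCOc1cc(OCC=C)c(OCC=C)cc1C=O
F2 | step 10 | 3-hydroxy-1-[4-methoxy-2,6-bis(methoxymethoxy)-3,5-diprenylphenyl]-2-prenyl-3-[2,4,5-tris(allyloxy)phenyl]propan-1-one (mixture of diastereomers) | C=CCOc1cc(OCC=C)c(OCC=C)cc1C(O)C(CC=C(C)C)C(=O)c1c(OCOC)c(CC=C(C)C)c(OC)c(CC=C(C)C)c1OCOC
F3 | step 10 | 1-[4-methoxy-2,6-bis(methoxymethoxy)-3,5-diprenylphenyl]-2-prenyl-3-[2,4,5-tris(allyloxy)phenyl]propane-1,3-dione (racemic) | C=CCOc1cc(OCC=C)c(OCC=C)cc1C(=O)C(CC=C(C)C)C(=O)c1c(OCOC)c(CC=C(C)C)c(OC)c(CC=C(C)C)c1OCOC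
F4 | step 10 | 5-hydroxy-7-methoxy-3,6,8-triprenyl-2-[2,4,5-tris(allyloxy)phenyl]-4H-chromen-4-one | COc1c(CC=C(C)C)c(O)c2c(=O)c(CC=C(C)C)c(-c3cc(OCC=C)c(OCC=C)cc3OCC=C)oc2c1CC=C(C)C
F5 | step 8 | 2-[(Z)-2-bromovinyl]-5-hydroxy-7-methoxy-3,6,8-triprenyl-4H-chromen-4-one | Br/C=C\c1oc2c(CC=C(C)C)c(OC)c(CC=C(C)C)c(O)c2c(=O)c1CC=C(C)C
F6 | step 5 | 1-(2,6-dihydroxy-4-methoxy-3,5-diprenylphenyl)-5-methylhex-4-en-1-one | CC(C)=CCCC(=O)c1c(O)c(CC=C(C)C)c(OC)c(CC=C(C)C)c1O
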